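**Plan**
1. Retrosynthesis, first cut: both (Z)-butylidene enol lactones are opened at C1–O2/C1–C7a and C1'–O2'/C1'–C7a' (double carbonylative enol lactonisation), and the C3–C3a and C3'–C3a' bonds are cut (C-acylation), leading back to a silyl-protected tricyclic diketone.
2. Second and third cuts: the C4'–C5' bond of the bicyclo[2.2.2]octane (6-endo radical conjugate addition) leads to a cis-fused bicyclic enedione; ring C is then cut at C7'–C6 and C4'–C7 (Diels–Alder) into cyclohex-2-enone and a 2-silyloxydiene made from ethyl (R)-4-chloro-3-hydroxybutanoate.
3. Forward order: chain assembly (steps 1–4), ring C onto ring A (step 5), enone and iodide (steps 6, 7), ring B and with it the bicycle (step 8), both lactone rings at once (steps 9–11), desilylation (step 12).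
4. Stereochemistry: C6' comes from the chiral pool; C7', C6 and C7 come from an endo Diels–Alder reaction on the diene face anti to the CH2Cl arm; C4' is fixed by the two-carbon tether; both exocyclic alkenes become Z through O-enolate capture.
5. Enabling feature: C7a', the ring-B carbon that finally carries the lactone carbonyl, is a ketone when the ring is closed. This makes C3a'=C4' an enone whose β-carbon C4' lies 1,4 across ring C from C7', the carbon that carries the C6'(O)–C5' chain.

Key step: step 8

Remark: carbons carry phthalide locants, unprimed for the half with cyclohexene ring A (C3a, C4, C5, C6, C7, C7a) and primed for the half inside the bicyclo[2.2.2]octene (ring B: C3a', C4', C5', C6', C7', C7a'; C6' bears the hydroxyl); ring C is C6–C7–C4'–C3a'–C7a'–C7'; intermediates keep the locants of the carbons they become. It is assumed that diene 5 reacts on the face anti to its CH2Cl arm (argued in step 5).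

**Route**

Step 1
Reactants: 1 ethyl (R)-4-chloro-3-hydroxybutanoate
Product: 2 ethyl (R)-3-(tert-butyldimethylsilyloxy)-4-chlorobutanoate
Conditions: TBSCl, imidazole, DMF, rt
Reagents that add atoms: tert-butyldimethylsilyl chloride, CC(C)(C)[Si](C)(C)Cl
Why: Standard silylation of the secondary alcohol, which also prevents epoxide formation from the chlorohydrin in the later basic steps; the stereocentre is not touched.

Step 2
Reactants: 2 ethyl (R)-3-(tert-butyldimethylsilyloxy)-4-chlorobutanoate
Product: 3 (R)-3-(tert-butyldimethylsilyloxy)-4-chloro-N-methoxy-N-methylbutanamide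
Conditions: MeNH(OMe)·HCl, i-PrMgCl, THF, −20 °C
Reagents that add atoms: N,O-dimethylhydroxylamine hydrochloride, CNOC.Cl
Why: Aminolysis of the ester by the magnesium amide gives the Weinreb amide, so that only one vinyl group is delivered in the next step.

Step 3
Reactants: 3 (R)-3-(tert-butyldimethylsilyloxy)-4-chloro-N-methoxy-N-methylbutanamide
Product: 4 (R)-5-(tert-butyldimethylsilyloxy)-6-chlorohex-1-en-3-one
Conditions: vinylmagnesium bromide, THF, 0 °C; then cold 1 M HCl
Reagents that add atoms: vinylmagnesium bromide, C=C[Mg]Br
Why: Weinreb ketone synthesis, in which the chelated tetrahedral adduct releases the vinyl ketone only on work-up, and the acidic quench keeps the freed amine from adding to the enone.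

Step 4
Reactants: 4 (R)-5-(tert-butyldimethylsilyloxy)-6-chlorohex-1-en-3-one
Product: 5 (3Z,5R)-3,5-bis(tert-butyldimethylsilyloxy)-6-chlorohexa-1,3-diene
Conditions: TBSOTf, Et3N, Et2O, 0 °C
Reagents that add atoms: tert-butyldimethylsilyl trifluoromethanesulfonate, CC(C)(C)[Si](C)(C)OS(=O)(=O)C(F)(F)F
Why: Soft enolisation at the only enolisable position gives the 2-silyloxydiene, and the favoured Z enol ether (silyloxy cis to the side chain) places the side chain on the outside of the s-cis diene.

Step 5
Reactants: 5 (3Z,5R)-3,5-bis(tert-butyldimethylsilyloxy)-6-chlorohexa-1,3-diene; 6 cyclohex-2-en-1-one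
Product: 7 cis-fused adduct, 6-(tert-butyldimethylsilyloxy)-5-[(1R)-1-(tert-butyldimethylsilyloxy)-2-chloroethyl]-3,4,4a,5,8,8a-hexahydronaphthalen-1(2H)-one with H-4a, H-5 and H-8a all cis (ring A ketone at C7a, silyl enol ether C7a'=C3a')
Conditions: Tf2NH (10 mol %), CH2Cl2, −78 → −40 °C; Et3N quench
Reagents that add atoms: none
Why: Acid-catalysed Diels–Alder reaction of a 2-silyloxydiene with a cyclic enone (the O-silylated enone is the dienophile), in which the nucleophilic terminus C7' bonds to the enone β-carbon C6 and C4' to the α-carbon C7, the endo transition state places H-C7', H-C6 and H-C7 cis, and the diene reacts in the conformer with C6'–H eclipsing C7'=C7a' (1,3-allylic strain with the cis silyloxy group) on the face anti to the CH2Cl arm and past the small silyloxy oxygen, which relays the chiral-pool centre to the three new ones.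

Step 6
Reactants: 7 cis-fused silyl enol ether adduct
Product: 8 5-[(1R)-1-(tert-butyldimethylsilyloxy)-2-chloroethyl]-2,3,4,4a,5,8a-hexahydronaphthalene-1,6-dione, cis-fused, H-4a, H-5 and H-8a all cis (ketones at C7a and C7a', enone C3a'=C4')
Conditions: Pd(OAc)2 (1.1 equiv), MeCN, 40 °C
Reagents that add atoms: none
Why: Saegusa–Ito oxidation, in which divalent palladium palladates C3a' and β-hydride elimination can only go towards C4', which unveils the C7a' ketone as the C3a'=C4' enone under neutral conditions that do not epimerise C7 or C7'.

Step 7
Reactants: 8 chloro enedione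
Product: 9 5-[(1R)-1-(tert-butyldimethylsilyloxy)-2-iodoethyl]-2,3,4,4a,5,8a-hexahydronaphthalene-1,6-dione, same configuration as 8
Conditions: NaI (10 equiv), butan-2-one, 80 °C
Reagents that add atoms: sodium iodide, [Na+].[I-]
Why: Finkelstein exchange of the primary chloride under neutral conditions gives a halide that a stannyl radical abstracts quickly, without base that would eliminate the β-silyloxy ketone or close a cyclopropane.

Step 8
Reactants: 9 iodo enedione
Product: 10 tricyclic diketone, 9-(tert-butyldimethylsilyloxy)octahydro-1,4-ethanonaphthalene-2,5(1H,3H)-dione (ketones at C7a' and C7a; ring A cis-fused on the side of the C6'–C5' bridge; the silyloxy group on C6' points towards the C7a'–C3a' bridge)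
Conditions: Bu3SnH (1.3 equiv, syringe pump), AIBN (0.2 equiv), benzene (0.01 M), 80 °C
Reagents that add atoms: none
Why: Bu3Sn• abstracts iodine from C5', and the nucleophilic primary radical adds to C4', the β-carbon of the ring-C enone, to give the C3a' α-keto radical, which is reduced by Bu3SnH; this is an intramolecular Giese-type radical conjugate addition, closest to known endo-mode alkyl radical cyclisations onto enones whose carbonyl lies inside the forming ring. The closure is 6-endo-trig for ring B (C3a', C4', C5', C6', C7', C7a') and, through C6–C7, 6-exo-trig for the second six-membered ring (C4', C5', C6', C7', C6, C7), so one bond completes the bicyclo[2.2.2]octane. The only new stereocentre, the bridgehead C4', is fixed by the tether: the chain is anchored on C7' and can reach C4' only across the face of ring C on which it sits, while C6' keeps its configuration with the silyloxy group over the open C7a'–C3a' bridge and its hydrogen towards ring A. The step needs 6-endo over 5-exo attack and cyclisation over direct reduction. The first is secured by polarity and strain, because attack at C3a' would hit the enone α-carbon, leave an unstabilised radical and form a bicyclo[3.2.1] ring; the second is secured by slow addition of the stannane at high dilution. The bridging approach is perpendicular to the enone plane, which is the trajectory the β-carbon requires.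

Step 9
Reactants: 10 tricyclic diketone
Product: 11 bis(β-diketone), the 3,6-dipentanoyl derivative of 10 (pentanoyl on C3a' and C3a), drawn as its bis-enol
Conditions: pentanoyl chloride (2.6 equiv), MgBr2·OEt2, i-Pr2NEt, CH2Cl2, rt
Reagents that add atoms: pentanoyl chloride, CCCCC(=O)Cl
Why: Soft-enolisation C-acylation of both ketones at their only methylene α-carbons, C3a (the ring-fusion carbon C7 would give a non-enolisable product) and C3a' (C7' is a bridgehead), installs the two pentanoyl groups that become C3, C8–C11 and C3', C8'–C11'.

Step 10
Reactants: 11 bis(β-diketone)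
Product: 12 bis(enol triflate), with trifluoromethanesulfonyloxy groups on C7a and C7a' and double bonds C7a=C3a and C7a'=C3a', each conjugated to its pentanoyl group
Conditions: Tf2O (2.4 equiv), Et3N, CH2Cl2, −78 °C
Reagents that add atoms: trifluoromethanesulfonic anhydride, O=S(=O)(OS(=O)(=O)C(F)(F)F)C(F)(F)F
Why: O-Sulfonylation of the two β-diketone enolates at the ring oxygen gives the endocyclic enol triflates, which puts a vinyl electrophile on exactly the two carbons that must carry the lactone carbonyls.

Step 11
Reactants: 12 bis(enol triflate)
Product: 13 6'-O-tert-butyldimethylsilyl ether of the target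
Conditions: CO (3 atm), Pd(PPh3)4 (10 mol %), LiCl, Et3N, DMF, 70 °C
Reagents that add atoms: carbon monoxide, [C-]#[O+]
Why: Double carbonylative enol lactonisation, in which oxidative addition of each vinyl triflate to zerovalent palladium and CO insertion give an acylpalladium that is captured by the oxygen of the neighbouring enolised pentanoyl ketone, closing each five-membered ring with the (Z)-butylidene geometry because the propyl group is kept away from C4 and C4'.

Step 12
Reactants: 13 silyl ether of the target
Product: 14 target, CNP0289078.1
Conditions: HF·pyridine, THF/pyridine, 0 °C → rt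
Reagents that add atoms: none
Why: Acidic fluoride cleaves the secondary silyl ether under conditions that leave the two base- and nucleophile-sensitive enol lactones intact; no stereocentre is affected.

**Compound list**
1 | ethyl (R)-4-chloro-3-hydroxybutanoate | CCOC(=O)C[C@@H](O)CCl | starting material
2 | ethyl (R)-3-(tert-butyldimethylsilyloxy)-4-chlorobutanoate | CCOC(=O)C[C@@H](O[Si](C)(C)C(C)(C)C)CCl | intermediate
3 | (R)-3-(tert-butyldimethylsilyloxy)-4-chloro-N-methoxy-N-methylbutanamide | CON(C)C(=O)C[C@@H](O[Si](C)(C)C(C)(C)C)CCl | intermediate
4 | (R)-5-(tert-butyldimethylsilyloxy)-6-chlorohex-1-en-3-one | C=CC(=O)C[C@@H](O[Si](C)(C)C(C)(C)C)CCl | intermediate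
5 | (3Z,5R)-3,5-bis(tert-butyldimethylsilyloxy)-6-chlorohexa-1,3-diene | C=C/C(O[Si](C)(C)C(C)(C)C)=C/[C@@H](O[Si](C)(C)C(C)(C)C)CCl | intermediate
6 | cyclohex-2-en-1-one | O=C1C=CCCC1 | starting material
7 | all-cis Diels–Alder adduct (ring A ketone, ring C silyl enol ether, side chain (1R)-1-silyloxy-2-chloroethyl on C7') | O=C2CCC[C@@H]1[C@H]([C@H](CCl)O[Si](C)(C)C(C)(C)C)C(O[Si](C)(C)C(C)(C)C)=CC[C@H]21 | intermediate
8 | cis-fused chloro enedione (enone C3a'=C4') | O=C2CCC[C@@H]1[C@H]([C@H](CCl)O[Si](C)(C)C(C)(C)C)C(=O)C=C[C@H]21 | intermediate
9 | cis-fused iodo enedione | O=C2CCC[C@@H]1[C@H]([C@H](CI)O[Si](C)(C)C(C)(C)C)C(=O)C=C[C@H]21 | intermediate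
10 | tricyclic diketone with the bicyclo[2.2.2]octane (C6' now formally S through a change of priorities only) | O=C2CCC[C@@H]1[C@H]3C(=O)C[C@H](C[C@@H]3O[Si](C)(C)C(C)(C)C)[C@H]21 | intermediate
11 | bis(β-diketone), bis-enol form | OC2=C(C(=O)CCCC)CC[C@@H]1[C@H]3C(O)=C(C(=O)CCCC)[C@H](C[C@@H]3O[Si](C)(C)C(C)(C)C)[C@H]21 | intermediate
12 | bis(enol triflate) | FC(F)(F)S(=O)(=O)OC2=C(C(=O)CCCC)CC[C@@H]1[C@H]3C(OS(=O)(=O)C(F)(F)F)=C(C(=O)CCCC)[C@H](C[C@@H]3O[Si](C)(C)C(C)(C)C)[C@H]21 | intermediate
13 | 6'-O-tert-butyldimethylsilyl ether of the target | CCC/C=C1\OC(=O)C2=C1CC[C@@H]1[C@H]3C4=C(/C(=C/CCC)OC4=O)[C@H](C[C@@H]3O[Si](C)(C)C(C)(C)C)[C@H]21 | intermediate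
14 | CNP0289078.1 | CCC/C=C1\OC(=O)C2=C1CC[C@@H]1[C@H]3C4=C(/C(=C/CCC)OC4=O)[C@H](C[C@@H]3O)[C@H]21 | target

**Step count**
Total steps: 12. Longest linear sequence: 12 steps (from 1; compound 6 enters at step 5).

**Steps most likely to fail**

Step 5. Risk: poor facial selectivity of the diene (the dienophile entering anti to the silyloxy oxygen instead of anti to the CH2Cl arm), or a Mukaiyama–Michael addition that stops before ring closure. Fallback: the stereocontrol is moved from the diene stereocentre to an external reagent. Diene 5 and enone 6 would be combined under a chiral oxazaborolidinium triflimide Lewis acid (protonated B-(o-tolyl)oxazaborolidine from α,α-diphenylprolinol), using the catalyst antipode whose enone-face preference matches the face that the (R)-diene must meet. This sets out from 5 and 6 and comes back at 7 without any new compound (F0).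

Step 8. Risk: hydrogen transfer to the primary radical before it cyclises, or a cyclisation slowed by the boat-like arrangement of ring C that the bridge requires. Fallback: a polar closure of the same bond, setting out from 9. Displacement of iodide with NaNO2 (DMSO, phloroglucinol) would give the nitro enedione F1. A catalytic amidine or guanidine base would form only the nitronate, the most acidic site, and its intramolecular Michael addition to C4' would give the 5'-nitro tricyclic diketone F2 as a mixture at C5'. Reductive denitration (Bu3SnH, AIBN, toluene, 110 °C) would then come back to the route at 10.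

Step 11. Risk: capture of the acylpalladium at carbon instead of oxygen (cyclopentenedione formation), or reduction of the vinyl triflate before CO insertion. Fallback: separate the carbonylation from the ring closure, setting out from 12. Methoxycarbonylation (CO, MeOH, Pd(OAc)2, 1,3-bis(diphenylphosphino)propane, Et3N) would give the bis(γ-keto methyl ester) F3. Hydrolysis (LiOH, THF/H2O, then acid) would give the bis(γ-keto acid) F4, which exists largely as its hydroxybutenolide ring tautomer. Dehydrative enol lactonisation (Ac2O, NaOAc, 80 °C) would give the (Z)-butylidene lactones and come back to the route at 13.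

Further compounds
F0 | step 5 | none | none
F1 | step 8 | nitro enedione, the 2-nitroethyl analogue of 9 | O=C2CCC[C@@H]1[C@H]([C@H](C[N+](=O)[O-])O[Si](C)(C)C(C)(C)C)C(=O)C=C[C@H]21
F2 | step 8 | 5'-nitro derivative of tricyclic diketone 10 (both C5' epimers) | O=C2CCC[C@@H]1[C@H]3C(=O)C[C@H](C([N+](=O)[O-])[C@@H]3O[Si](C)(C)C(C)(C)C)[C@H]21
F3 | step 11 | bis(γ-keto methyl ester), methoxycarbonyl on C7a and C7a' | COC(=O)C2=C(C(=O)CCCC)CC[C@@H]1[C@H]3C(C(=O)OC)=C(C(=O)CCCC)[C@H](C[C@@H]3O[Si](C)(C)C(C)(C)C)[C@H]21
F4 | step 11 | bis(γ-keto acid), open form | OC(=O)C2=C(C(=O)CCCC)CC[C@@H]1[C@H]3C(C(=O)O)=C(C(=O)CCCC)[C@H](C[C@@H]3O[Si](C)(C)C(C)(C)C)[C@H]21
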